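I decide to follow one thing in this flask, the loss rate of substrate per unit of substrate standing, and to let the adducts wait.

the same everywhere: partner 0.102 M
- amber: substrate 0.19 M; run made earlier
- flask: substrate 0.097 M; time 20 d

amber run (percent of the substrate charged)

| time / h | substrate / % | mono adduct / % |
|---|---|---|
| 6.00 | 57.6 | 3.1 |
| 15.0 | 35.3 | 7.0 |
| 30.0 | 19.5 | 8.2 |
| 50.0 | 12.7 | 8.7 |

(standard deviation of a reading: 0.5 percentage points)

- the analysis behind the earlier runs scatters by 0.5 percentage points, standard deviation
- a reading or a percentage of mono adduct counts all its forms, free or not
- a reading of substrate is of its free form alone

* the substrate standing at 20 d, as a percentage of the substrate charged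
* the mono adduct standing at 20 d, as a percentage of the substrate charged
* the other mono adduct standing at 20 d, as a percentage of the substrate charged
* the double product standing at 20 d, as a percentage of the substrate charged

In the amber run that rate reads as falling roughly in step with substrate itself. The rate divided by substrate, a second-order constant, reads 0.646 M⁻¹ h⁻¹ up to the first reading and 0.724 M⁻¹ h⁻¹ up to the last. By then the amber run has lost 0.166 M of substrate, more than the 0.102 M of partner charged. So I take substrate as pulling on itself, and I read the small rise in the constant as a correction from partner.

With the last constant I reckon the start of this flask at 0.0702 h⁻¹, about half the 0.137 h⁻¹ reckoned the same way for the amber run. Falling substrate slows it, and the accumulated slowing over 20 d is what I call the slowing factor, one plus the constant times the charge times the time: 34.7. On this reckoning the substrate left in this flask is the inverse of that factor, 2.88%, an estimate that I expect partner's correction to lower. My figure is higher than the forecast's.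

The forecast gives substrate 0.3%, mono adduct 10%, other mono adduct 45% and double product 44%, reasoning that “each partner must carry two reactive sites”.

The flask gives substrate 0.458%, mono adduct 2.96%, other mono adduct 9.32% and double product 29.6%.

    substrate + partner → other mono adduct (k = 0.0735 M⁻¹ h⁻¹)
    substrate + partner → mono adduct (k = 0.0916 M⁻¹ h⁻¹)
    2 substrate → self-condensation product (k = 0.258 M⁻¹ h⁻¹)
    partner + other mono adduct → double product (k = 0.0369 M⁻¹ h⁻¹)
    substrate + mono adduct ⇌ idle adduct, settled at all times (K = 3.72 M⁻¹)
    partner + mono adduct → double product (k = 0.118 M⁻¹ h⁻¹)

In this flask self-condensation product, each counted as two substrate, stands at 57.7%, and my estimate of 2.88% lies above the substrate found by a factor of 6.29. The neighbouring flask has partner cut to 0.061 M and the same substrate charge, so the reckoning gives the same slowing factor, 34.7, and the same 2.88%. Its substrate stands at 1.35%, which narrows the gap to a factor of 2.13. Its double product stands at 15.4%, and its self-condensation product at 69.0%.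

The runs stem from a simulated flask from invented constants; noise was put on by code.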